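Monday's flask runs for 8.0 h where Saturday's runs for 2.0 h, from the same charge, so we must know what the extra time can still buy.

| flask | substrate | partner | free catalyst | remark | time |
|---|---|---|---|---|---|
| blue | 0.050 M | 5 equiv | 0.13 mol% | run made earlier |  |
| green | 0.050 M | 5 equiv | 0.3 mol% | run made earlier |  |
| teal | 0.075 M | 5 equiv | 0.2 mol% | run made earlier |  |
| Saturday's | 0.050 M | 5.00 equiv | 0.2 mol% |  | 2.0 h |
| Monday's | 0.050 M | 5.00 equiv | 0.2 mol% |  | 8.0 h |

- blue (time / min: product / %, substrate / %): 8.00: 4.0, 96.2; 25.0: 11.3, 89.0; 40.0: 17.3, 82.7; 60.0: 23.3, 75.9; 90.0: 32.4, 68.0; 120: 38.6, 61.1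
- green (time / min: product / %, substrate / %): 10.0: 11.0, 88.8; 15.0: 16.4, 84.1; 25.0: 25.9, 74.0; 40.0: 39.0, 61.6; 80.0: 66.2, 34.0; 120: 83.0, 16.9
- teal (time / min: product / %, substrate / %): 25.0: 20.7, 78.9; 50.0: 38.5, 61.6; 80.0: 54.5, 44.8; 90.0: 59.0, 40.3; 120: 70.5, 29.1

(readings scatter by 0.3 percentage points)

- what was read earlier has a scatter of 0.3 percentage points, one standard deviation

- which of the two ends with the higher amount of product, in percent of the substrate charged ("neither" if they lie within 2 percentage points) (Saturday's / Monday's / neither)
- product at the end, in percent of the substrate charged, Saturday's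
- product at the end, in percent of the substrate charged, Monday's

In the earlier runs product divided by time falls steadily, so we let the rate fade exponentially with a constant k and integrate. With c for product in percent of the substrate charged, and R for the initial rate over k:

c(t) = R · (1 − exp(−k·t))

R = c(t) · c(t) / (2 · c(t) − c(2t))

The loading enters R in proportion, for both flasks alike. The green readings at 40.0 min and 80.0 min, rescaled to Saturday's loading, give 85.9%: this is the reach, the product a flask approaches as its rate fades away. Their fade constant is 0.00901 min⁻¹. The blue readings give 0.00701 min⁻¹ and a reach of 104%.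

Saturday's barely feels this disagreement, at 59.2% from blue against 56.8% from green. Monday's feels it fully, since by then green's fade has delivered nearly all of the reach, so k is the number to know well. We take green, whose denominator stands further above the scatter, and expect 84.8% for Monday's.

The forecast, built on “catalyst decaying over time”, says Monday's, with 60.5% (58% to 63%) and 93% (87% to 98%), which for Monday's stands higher than our figure.

The flasks give 57.5% on Saturday's and 76.8% on Monday's, so Monday's ends higher.

    partner + free catalyst → catalyst intermediate A (k = 0.510 L mol⁻¹ s⁻¹)
    substrate + catalyst intermediate B → catalyst intermediate C (k = 170 L mol⁻¹ s⁻¹)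
    catalyst intermediate D → free catalyst + product (k = 0.170 s⁻¹)
    catalyst intermediate A → catalyst intermediate B (k = 0.750 s⁻¹)
    partner → decomposed reagent (k = 1.90 × 10⁻⁴ s⁻¹)
    catalyst intermediate C ⇌ by-product + catalyst intermediate D (K = 0.150 M, k = 2.40 s⁻¹)

Monday's stops at 76.8% with 23% of the substrate unused, because partner, down to 0.11% of its charge and so the limiting reagent despite its excess, goes by itself to decomposed reagent: the same flask without that path ends at 100%. Monday's own product at 4.00 h and 8.00 h puts the reach at 76.9%, lower than our 85.9%. Saturday's own product at 1.00 h and 2.00 h puts the reach at 85.5%, against the 76.9% that Saturday's flask holds after 20.0 h.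

The readings were computed on assumed constants; the scatter is artificial.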